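How far does the red flask get in 50 min, and how does its opening rate answer to catalyst and coupling partner?

| flask | starting material | coupling partner | catalyst | time |
|---|---|---|---|---|
| green | 1.00 M | 1.10 M | 0.100 M |  |
| ochre | 0.500 M | 0.600 M | 0.100 M |  |
| grey | 1.00 M | 1.10 M | 0.200 M |  |
| blue | 0.500 M | 1.10 M | 0.100 M |  |
| red | 1.00 M | 1.10 M | 0.100 M | 50 min |

| run | time / min | [product] / M |
|---|---|---|
| green run | 3.3 | 0.063 |
| green run | 6.7 | 0.151 |
| green run | 10 | 0.235 |
| green run | 13 | 0.310 |
| green run | 17 | 0.392 |
| green run | 20 | 0.456 |
| ochre run | 3.3 | 0.070 |
| ochre run | 6.7 | 0.123 |
| ochre run | 10 | 0.181 |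
| ochre run | 13 | 0.224 |
| ochre run | 17 | 0.261 |
| ochre run | 20 | 0.304 |
| grey run | 3.3 | 0.293 |
| grey run | 6.7 | 0.579 |
| grey run | 10 | 0.775 |
| grey run | 13 | 0.883 |
| grey run | 17 | 0.958 |
| grey run | 20 | 0.986 |
| blue run | 3.3 | 0.079 |
| blue run | 6.7 | 0.106 |
| blue run | 10 | 0.157 |
| blue run | 13 | 0.190 |
| blue run | 17 | 0.262 |
| blue run | 20 | 0.296 |

(each reading ± 0.01 M)

- how the opening rate goes with [catalyst] round the charge of the green run: the exponent of the rate at two percent of starting material gone to product
- how the opening rate goes with [coupling partner] round the charge of the green run: the exponent of the rate at two percent of starting material gone to product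
- the ochre run starts with 0.500 M less of starting material and of coupling partner than the green run, and with no product. Compared where both hold the same amount of starting material, once fifteen percent of what the ochre run was charged with has turned into product, is the ochre run faster, slower or alike (within a tenth)?
- product in the red run at 50 min, as a share of the starting material charged

- Overall: starting material + coupling partner -> product, with catalyst as catalyst.
- Constant volume, constant temperature.
- Bound and free are read together.
- "The second partner" is coupling partner.
- An order is taken over about fifteen percent of the charge, up and down.

1. The green run reads 0.310 M of product at 13 min, an average of 0.0238 M min⁻¹. The grey run, with 0.200 M of catalyst against 0.100 M, reads 0.293 M at 3.3 min, an average of 0.0888 M min⁻¹. These two averages stand in a ratio of 3.72, so the readings put the catalyst exponent at about 1.90.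

2. The ochre run is charged like the green run once 0.500 M of starting material has gone, coupling partner included, but holds no product (a same-excess experiment). My reckoning takes the ochre run as the next stretch of the green run.

3. Let a step be the stretch over which the product made comes to half of the starting material held at its start, and v the average rate over it. The green run reads 0.456 M at 20 min, so v = 0.0228 M min⁻¹; carried to the end of the first step, that rate gives a step of 21.9 min.

4. The ochre run's own first step ends at 0.250 M of product. A line through its readings of 0.224 M at 13 min and 0.304 M at 20 min reaches that amount at 15.3 min, so v = 0.0164 M min⁻¹.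

5. The slowing factor f, the average rate of one step over that of the step before, is 0.718.

6. My reckoning takes f as unchanged for the steps that follow. The third step then runs at 0.0117 M min⁻¹ and takes 10.6 min. The red run, charged like the green run, therefore completes 3 steps at 47.8 min, with 87.5% of its charge turned into product. That mark comes earlier than 50 min, and the remaining time at 0.00843 M min⁻¹ carries the red run to 89.3%.

7. The forecast gives a catalyst exponent of 1.9 (1.6 to 2.3) and a coupling-partner exponent of 0 (−0.2 to 0.2), reasoning “so the order in coupling partner is about zero”. It calls the ochre comparison alike and puts the red run at 85% (78% to 91%), lower than my 89.3%.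

8. The flask gives a catalyst exponent of 2.0, a coupling-partner exponent of 0.39, the ochre comparison alike, and 88.4% in the red run.

    catalyst + starting material ⇌ catalyst-substrate complex, settled at all times (4.880 M⁻¹)
    catalyst + coupling partner ⇌ catalyst-reagent complex, settled at all times (2.830 M⁻¹)
    catalyst-substrate complex + catalyst-reagent complex → product + 2 catalyst (16.98 M⁻¹ min⁻¹)
    starting material + coupling partner ⇌ idle substrate-reagent adduct, settled at all times (2.880 M⁻¹)

The coupling-partner exponent of 0.39 lies above the forecast's top of 0.2. The red run holds 88.4% at 50 min, where the chain built on f of 0.718 gave 89.3%. In the grey run the same chain, its 47.8 min divided by the simulated rate ratio of 4.0, puts 0.875 M of product at 12.1 min, and the grey run reads 0.775 M at 10 min and 0.883 M at 13 min. Starting material tied up with coupling partner as idle substrate-reagent adduct is the main reason the red run stops at 88.4%; without that adduct it reaches 96.4%.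

(The earlier runs and the new flask stem from a simulated flask for substances that don't exist; scatter was added.)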